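**Strategy.** The side chain (C1′ on C2 of the chromene, numbered outward) is cut at the C2′–C3′ single bond, between the two-carbon tether on the quaternary C2 of the 2H-pyran ring and the CH terminus of the (E)-C3′=C4′ alkene. In one operation, 9-BBN hydroboration of a C2-vinyl group and B-alkyl Suzuki–Miyaura coupling with an (E)-alkenyl iodide join the whole chromene to the whole acid-bearing dienoate chain. This exploits that the cis-disubstituted, styrenic ring alkene C3=C4 hydroborates far more slowly than the C2-vinyl. The precursor is a silyl-protected (S)-2-methyl-2-vinyl-2H-chromene, made by Pd-catalysed asymmetric allylic etherification and ring-closing metathesis.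

Key step: step 12

Remark: the ligand enantiomer in step 4 is assigned by analogy with related additions of acidic pronucleophiles to isoprene monoepoxide; its antipode is taken if the first batch proves to be the (S)-ether.

**Step 1**
Reactants: 1 2,3-dimethylbenzene-1,4-diol (2,3-dimethylhydroquinone)
Product: 2 4-[(tert-butyldimethylsilyl)oxy]-2,3-dimethylphenol
Conditions: TBSCl (0.9 equiv), imidazole, DMF, 0 °C → rt; unreacted 1 recovered
Reagents that add atoms: tert-butyldimethylsilyl chloride, CC(C)(C)[Si](C)(C)Cl
Why: Phenol silylation; the two hydroxyls of the symmetrical hydroquinone are equivalent, so sub-stoichiometric TBSCl should give a single mono-ether, separable from recovered diol and bis-ether.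

**Step 2**
Reactants: 2 4-[(tert-butyldimethylsilyl)oxy]-2,3-dimethylphenol
Product: 3 5-[(tert-butyldimethylsilyl)oxy]-2-hydroxy-3,4-dimethylbenzaldehyde
Conditions: MgCl2, Et3N, (CH2O)n, MeCN, reflux
Reagents that add atoms: paraformaldehyde (formaldehyde), C=O
Why: Magnesium-mediated ortho-formylation (Casnati–Skattebøl): the magnesium phenoxide directs formaldehyde to the only free ortho position and a second formaldehyde oxidises the hydroxymethyl intermediate, while the aryl silyl ether is inert to MgCl2/Et3N.

**Step 3**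
Reactants: 3 5-[(tert-butyldimethylsilyl)oxy]-2-hydroxy-3,4-dimethylbenzaldehyde
Product: 4 4-[(tert-butyldimethylsilyl)oxy]-6-ethenyl-2,3-dimethylphenol
Conditions: MePPh3Br (2.5 equiv), NaHMDS (2.4 equiv), THF, 0 °C → rt
Reagents that add atoms: methyltriphenylphosphonium bromide, C[P+](c1ccccc1)(c1ccccc1)c1ccccc1.[Br-]
Why: Wittig methylenation of the salicylaldehyde, with the first equivalent of ylide spent on deprotonating the phenol, should give the 2-vinylphenol without touching the silyl ether.

**Step 4**
Reactants: 4 4-[(tert-butyldimethylsilyl)oxy]-6-ethenyl-2,3-dimethylphenol; 5 2-methyl-2-vinyloxirane (isoprene monoepoxide, racemic)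
Product: 6 (2R)-2-{4-[(tert-butyldimethylsilyl)oxy]-6-ethenyl-2,3-dimethylphenoxy}-2-methylbut-3-en-1-ol
Conditions: Pd2(dba)3·CHCl3 (1 mol %), (S,S)-DACH-phenyl Trost ligand (3 mol %), 5 (1.5 equiv), CH2Cl2, rt
Reagents that add atoms: none
Why: Pd-catalysed dynamic kinetic asymmetric allylic etherification (Trost AAA) of the racemic vinyl epoxide: the π-allyl–Pd alkoxide deprotonates the phenol and the ion pair returns the phenoxide to the proximal tertiary terminus, while rapid π–σ–π equilibration lets the chiral ligand funnel both epoxide enantiomers to the (R)-configured tertiary ether, which is the new stereocentre.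

**Step 5**
Reactants: 6 (2R)-2-{4-[(tert-butyldimethylsilyl)oxy]-6-ethenyl-2,3-dimethylphenoxy}-2-methylbut-3-en-1-ol
Product: 7 [(2R)-6-[(tert-butyldimethylsilyl)oxy]-2,7,8-trimethyl-2H-chromen-2-yl]methanol
Conditions: Grubbs II (3 mol %), CH2Cl2, 40 °C, light excluded
Reagents that add atoms: none
Why: Ring-closing metathesis between the styrenyl and the allylic vinyl group closes the six-membered pyran ring with loss of ethylene; the quaternary stereocentre takes no part, and the ether cannot undergo Claisen rearrangement because both ortho positions and the para position are substituted.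

**Step 6**
Reactants: 7 [(2R)-6-[(tert-butyldimethylsilyl)oxy]-2,7,8-trimethyl-2H-chromen-2-yl]methanol
Product: 8 (2R)-6-[(tert-butyldimethylsilyl)oxy]-2,7,8-trimethyl-2H-chromene-2-carbaldehyde
Conditions: Dess–Martin periodinane (1.2 equiv), CH2Cl2, 0 °C → rt, light excluded; used directly
Reagents that add atoms: none
Why: Dess–Martin oxidation of the neopentyl-type primary alcohol gives an aldehyde with no α-hydrogen, so the stereocentre cannot epimerise by enolisation.

**Step 7**
Reactants: 8 (2R)-6-[(tert-butyldimethylsilyl)oxy]-2,7,8-trimethyl-2H-chromene-2-carbaldehyde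
Product: 9 (2S)-6-[(tert-butyldimethylsilyl)oxy]-2-ethenyl-2,7,8-trimethyl-2H-chromene
Conditions: MePPh3Br (1.5 equiv), NaHMDS (1.4 equiv), THF, −78 → 0 °C, light excluded
Reagents that add atoms: methyltriphenylphosphonium bromide, C[P+](c1ccccc1)(c1ccccc1)c1ccccc1.[Br-]
Why: Wittig methylenation of the non-enolisable aldehyde installs the C2-vinyl group at low temperature, leaving the C2 stereocentre and the silyl ether intact (the descriptor changes from R to S only because the priorities change).

**Step 8**
Reactants: 10 methyl (triphenylphosphoranylidene)acetate; 11 5-bromo-2-methylpent-2-ene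
Product: 13 methyl 6-methyl-2-(triphenylphosphoranylidene)hept-5-enoate, via phosphonium bromide 12 (not isolated)
Conditions: NaI (0.2 equiv), MeCN, reflux; then aq. NaOH, CH2Cl2, 0 °C
Reagents that add atoms: none
Why: C-Alkylation of the ester-stabilised ylide by the primary halide (iodide formed in situ by Finkelstein exchange) gives the α-substituted phosphonium salt, which cold aqueous hydroxide deprotonates back to a stabilised ylide.

**Step 9**
Reactants: 14 pent-4-yn-1-ol
Product: 16 (E)-5-iodo-4-methylpent-4-en-1-ol, via alkenylalane 15 (not isolated)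
Conditions: Me3Al (3 equiv), Cp2ZrCl2 (0.25 equiv), CH2Cl2, 0 °C → rt; then I2, THF, −30 → 0 °C
Reagents that add atoms: trimethylaluminium, C[Al](C)C; iodine, II
Why: Zirconium-catalysed methylalumination (Negishi carboalumination) adds methyl and aluminium syn across the terminal alkyne with aluminium on the terminal carbon, and iodinolysis with retention should give the (E)-iodoalkene.

**Step 10**
Reactants: 16 (E)-5-iodo-4-methylpent-4-en-1-ol
Product: 17 (E)-5-iodo-4-methylpent-4-enal
Conditions: Dess–Martin periodinane (1.2 equiv), CH2Cl2, 0 °C → rt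
Reagents that add atoms: none
Why: Dess–Martin oxidation of the primary alcohol to the aldehyde; the vinyl iodide is inert and the mild conditions avoid alkene isomerisation.

**Step 11**
Reactants: 17 (E)-5-iodo-4-methylpent-4-enal; 13 methyl 6-methyl-2-(triphenylphosphoranylidene)hept-5-enoate
Product: 18 methyl (2E,6E)-7-iodo-6-methyl-2-(4-methylpent-3-en-1-yl)hepta-2,6-dienoate
Conditions: toluene, 80 °C
Reagents that add atoms: none
Why: Wittig olefination with an α-substituted ester-stabilised ylide should give the (2E)-enoate (ester trans to the new chain) through the less crowded oxaphosphetane, the minor (2Z)-isomer being removed by chromatography.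

**Step 12**
Reactants: 9 (2S)-6-[(tert-butyldimethylsilyl)oxy]-2-ethenyl-2,7,8-trimethyl-2H-chromene; 18 methyl (2E,6E)-7-iodo-6-methyl-2-(4-methylpent-3-en-1-yl)hepta-2,6-dienoate
Product: 20 methyl (2E,6E)-9-[(2S)-6-[(tert-butyldimethylsilyl)oxy]-2,7,8-trimethyl-2H-chromen-2-yl]-6-methyl-2-(4-methylpent-3-en-1-yl)nona-2,6-dienoate, via B-alkyl-9-BBN adduct 19 (not isolated)
Conditions: 9-BBN dimer (0.6 equiv), THF, 0 °C → rt; then 3 M aq. K3PO4, 18, PdCl2(dppf)·CH2Cl2 (5 mol %), AsPh3 (5 mol %), DMF, rt, degassed, light excluded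
Reagents that add atoms: none
Why: 9-BBN adds to the C2-vinyl group by a four-centre, anti-Markovnikov syn-hydroboration to give the primary alkylborane 19; after activation by the aqueous base its alkyl group transmetalates with retention to the (E)-alkenyl–Pd(II) iodide formed by stereoretentive oxidative addition of 18, and reductive elimination forges the C2′(sp3)–C3′(sp2) bond. The closest known reaction type is the B-alkyl Suzuki–Miyaura fragment coupling of 9-BBN adducts with (E)-1-iodo-2-methylalkenes. No ring is closed and no stereocentre is created: the C2 stereocentre lies two atoms from boron and is untouched, and the C3′=C4′ and C7′=C8′ geometries are carried over from 18. The step needs chemoselectivity for the monosubstituted vinyl over the cis-disubstituted styrenic C3=C4 of the pyran ring, which the strong preference of 9-BBN for terminal alkenes and the adjacent quaternary C2 should secure. It also needs boron on the terminal carbon, which places boron 1,3 to O1 and so excludes β-alkoxy elimination. Residual B–H is destroyed by the aqueous base before 18 is added, so the enoate is not reduced, and phosphate at room temperature should spare the ortho-methyl-flanked aryl silyl ether and the methyl ester.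

**Step 13**
Reactants: 20 methyl (2E,6E)-9-[(2S)-6-[(tert-butyldimethylsilyl)oxy]-2,7,8-trimethyl-2H-chromen-2-yl]-6-methyl-2-(4-methylpent-3-en-1-yl)nona-2,6-dienoate
Product: 21 (2E,6E)-9-[(2S)-6-hydroxy-2,7,8-trimethyl-2H-chromen-2-yl]-6-methyl-2-(4-methylpent-3-en-1-yl)nona-2,6-dienoic acid (CNP0158414.1)
Conditions: LiOH·H2O (8 equiv), THF/MeOH/H2O, degassed, 45 °C, light excluded; then 1 M HCl to pH 3–4, 0 °C
Reagents that add atoms: lithium hydroxide, [Li+].[OH-]
Why: Hydroxide saponifies the methyl enoate (BAc2) and cleaves the aryl silyl ether by attack at silicon with phenoxide as leaving group, so one operation liberates acid and phenol; the C2 stereocentre and the alkene geometries are not affected by base.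

**Compound list**
1 | 2,3-dimethylbenzene-1,4-diol | Cc1c(O)ccc(O)c1C | starting material
2 | 4-[(tert-butyldimethylsilyl)oxy]-2,3-dimethylphenol | Cc1c(O)ccc(O[Si](C)(C)C(C)(C)C)c1C | intermediate
3 | 5-[(tert-butyldimethylsilyl)oxy]-2-hydroxy-3,4-dimethylbenzaldehyde | O=Cc1cc(O[Si](C)(C)C(C)(C)C)c(C)c(C)c1O | intermediate
4 | 4-[(tert-butyldimethylsilyl)oxy]-6-ethenyl-2,3-dimethylphenol | C=Cc1cc(O[Si](C)(C)C(C)(C)C)c(C)c(C)c1O | intermediate
5 | 2-methyl-2-vinyloxirane (racemic) | CC1(C=C)CO1 | starting material
6 | (2R)-2-{4-[(tert-butyldimethylsilyl)oxy]-6-ethenyl-2,3-dimethylphenoxy}-2-methylbut-3-en-1-ol | OC[C@@](Oc1c(C=C)cc(O[Si](C)(C)C(C)(C)C)c(C)c1C)(C)C=C | intermediate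
7 | [(2R)-6-[(tert-butyldimethylsilyl)oxy]-2,7,8-trimethyl-2H-chromen-2-yl]methanol | OC[C@@]1(C)C=Cc2cc(O[Si](C)(C)C(C)(C)C)c(C)c(C)c2O1 | intermediate
8 | (2R)-6-[(tert-butyldimethylsilyl)oxy]-2,7,8-trimethyl-2H-chromene-2-carbaldehyde | O=C[C@@]1(C)C=Cc2cc(O[Si](C)(C)C(C)(C)C)c(C)c(C)c2O1 | intermediate
9 | (2S)-6-[(tert-butyldimethylsilyl)oxy]-2-ethenyl-2,7,8-trimethyl-2H-chromene | C=C[C@@]1(C)C=Cc2cc(O[Si](C)(C)C(C)(C)C)c(C)c(C)c2O1 | intermediate
10 | methyl (triphenylphosphoranylidene)acetate | COC(=O)C=P(c1ccccc1)(c1ccccc1)c1ccccc1 | starting material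
11 | 5-bromo-2-methylpent-2-ene | CC(C)=CCCBr | starting material
12 | (1-methoxy-6-methyl-1-oxohept-5-en-2-yl)triphenylphosphonium bromide | COC(=O)C(CCC=C(C)C)[P+](c1ccccc1)(c1ccccc1)c1ccccc1.[Br-] | intermediate
13 | methyl 6-methyl-2-(triphenylphosphoranylidene)hept-5-enoate | COC(=O)C(CCC=C(C)C)=P(c1ccccc1)(c1ccccc1)c1ccccc1 | intermediate
14 | pent-4-yn-1-ol | C#CCCCO | starting material
15 | (E)-[5-(dimethylalumanyloxy)-2-methylpent-1-en-1-yl]dimethylalane | C[Al](C)OCCC/C(C)=C/[Al](C)C | intermediate
16 | (E)-5-iodo-4-methylpent-4-en-1-ol | OCCC/C(C)=C/I | intermediate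
17 | (E)-5-iodo-4-methylpent-4-enal | O=CCC/C(C)=C/I | intermediate
18 | methyl (2E,6E)-7-iodo-6-methyl-2-(4-methylpent-3-en-1-yl)hepta-2,6-dienoate | CC(C)=CCC/C(=C\CC/C(C)=C/I)C(=O)OC | intermediate
19 | 9-{2-[(2S)-6-[(tert-butyldimethylsilyl)oxy]-2,7,8-trimethyl-2H-chromen-2-yl]ethyl}-9-borabicyclo[3.3.1]nonane | B1(CC[C@@]2(C)C=Cc3cc(O[Si](C)(C)C(C)(C)C)c(C)c(C)c3O2)C2CCCC1CCC2 | intermediate
20 | methyl (2E,6E)-9-[(2S)-6-[(tert-butyldimethylsilyl)oxy]-2,7,8-trimethyl-2H-chromen-2-yl]-6-methyl-2-(4-methylpent-3-en-1-yl)nona-2,6-dienoate | CC(C)=CCC/C(=C\CC/C(C)=C/CC[C@@]1(C)C=Cc2cc(O[Si](C)(C)C(C)(C)C)c(C)c(C)c2O1)C(=O)OC | intermediate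
21 | (2E,6E)-9-[(2S)-6-hydroxy-2,7,8-trimethyl-2H-chromen-2-yl]-6-methyl-2-(4-methylpent-3-en-1-yl)nona-2,6-dienoic acid | CC(C)=CCC/C(=C\CC/C(C)=C/CC[C@@]1(C)C=Cc2cc(O)c(C)c(C)c2O1)C(=O)O | target

**Totals**
Total step count: 13.
Longest linear sequence: 9 steps (steps 1–7, 12 and 13).

**Steps most likely to fail**

1. Step 4. The hindered, doubly ortho-substituted phenoxide may attack the primary allyl terminus or react slowly, and the tertiary allyl aryl ether may re-ionise on palladium, eroding regio- and enantiopurity. The fallback sets out from 3 and comes back at 9, building the stereocentre by oxypalladation instead of allylic etherification. Wittig reaction of 3 with 1-(triphenylphosphoranylidene)propan-2-one (toluene, 80 °C) should give the enone F1. Hydrogenation (H2, Pd/C, EtOAc) should give the saturated ketone F2. Wittig reaction with ethylidenetriphenylphosphorane (EtPPh3Br, NaHMDS, THF) should give the alkenylphenol F3 as an E/Z mixture. An enantioselective Wacker-type cyclisation (Pd(TFA)2, the Bn-BOXAX enantiomer that delivers the R product, p-benzoquinone, MeOH, 60 °C) should give the vinylchromane F4; ligand-controlled oxypalladation sets the quaternary centre and β-hydride elimination toward the methyl group leaves the vinyl group. Benzylic dehydrogenation with DDQ (dioxane, 80 °C) should then give 9.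

2. Step 12. Hydroboration may partly reach the ring C3=C4 alkene, the alkylborane may transmetalate slowly or protodeboronate, and the aqueous base may remove the silyl ether during coupling. The fallback sets out from 9 and comes back at 20, forming the same C2′–C3′ bond by a base-free organozinc coupling. Hydroboration with 9-BBN and oxidation with NaBO3·4H2O should give the primary alcohol F5, which chromatography frees of any ring-hydroborated material. Iodination (I2, PPh3, imidazole, CH2Cl2) should give the iodide F6. Zinc insertion (Zn dust, LiCl, THF) should give the alkylzinc iodide F7, used in solution. Negishi coupling with 18 (Pd2(dba)3, SPhos, THF/NMP, rt) should give 20.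

3. Step 8. C-Alkylation of the stabilised ylide by an unactivated homoallylic halide may be sluggish, with competing elimination of the halide and incomplete conversion through transylidation. The fallback sets out from 11 and comes back at 18, replacing the phosphorane by a phosphonate carbanion. Alkylation of the sodium salt of trimethyl phosphonoacetate with 11 (NaH, DMSO, 50 °C) should give the phosphonate F8. Horner–Wadsworth–Emmons reaction of F8 with 17 (NaH, THF, 0 °C → rt) should give 18 after chromatographic removal of the (2Z)-isomer.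

**Further compounds**
F1 | step 4 | (E)-4-{5-[(tert-butyldimethylsilyl)oxy]-2-hydroxy-3,4-dimethylphenyl}but-3-en-2-one | CC(=O)/C=C/c1cc(O[Si](C)(C)C(C)(C)C)c(C)c(C)c1O
F2 | step 4 | 4-{5-[(tert-butyldimethylsilyl)oxy]-2-hydroxy-3,4-dimethylphenyl}butan-2-one | CC(=O)CCc1cc(O[Si](C)(C)C(C)(C)C)c(C)c(C)c1O
F3 | step 4 | 4-[(tert-butyldimethylsilyl)oxy]-2,3-dimethyl-6-(3-methylpent-3-en-1-yl)phenol (E/Z mixture) | CC=C(C)CCc1cc(O[Si](C)(C)C(C)(C)C)c(C)c(C)c1O
F4 | step 4 | (2R)-6-[(tert-butyldimethylsilyl)oxy]-2-ethenyl-2,7,8-trimethyl-3,4-dihydro-2H-chromene | C=C[C@@]1(C)CCc2cc(O[Si](C)(C)C(C)(C)C)c(C)c(C)c2O1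
F5 | step 12 | 2-[(2S)-6-[(tert-butyldimethylsilyl)oxy]-2,7,8-trimethyl-2H-chromen-2-yl]ethan-1-ol | OCC[C@@]1(C)C=Cc2cc(O[Si](C)(C)C(C)(C)C)c(C)c(C)c2O1
F6 | step 12 | (2S)-6-[(tert-butyldimethylsilyl)oxy]-2-(2-iodoethyl)-2,7,8-trimethyl-2H-chromene | ICC[C@@]1(C)C=Cc2cc(O[Si](C)(C)C(C)(C)C)c(C)c(C)c2O1
F7 | step 12 | {2-[(2S)-6-[(tert-butyldimethylsilyl)oxy]-2,7,8-trimethyl-2H-chromen-2-yl]ethyl}zinc iodide | I[Zn]CC[C@@]1(C)C=Cc2cc(O[Si](C)(C)C(C)(C)C)c(C)c(C)c2O1
F8 | step 8 | methyl 2-(dimethoxyphosphoryl)-6-methylhept-5-enoate | COC(=O)C(CCC=C(C)C)P(=O)(OC)OC
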